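## Retrosynthetic overview

1. Target ⇐ DMAP acetylation of the C13 alcohol ⇐ ring-closing metathesis at C6=C7 (the 14-membered ring, formed last).
2. Metathesis precursor ⇐ intermolecular indium-mediated 2-(methoxycarbonyl)allylation forming C1–C2, between an achiral C2–C6 enal and a (Z)-2-(bromomethyl)enoate carrying C7–C14; the cis-γ-lactone closes in the same operation (second ring).
3. Bromide ⇐ Baylis–Hillman reaction and SN2′ bromination at C1 ⇐ Brown allylation of an α,β-epoxy aldehyde (sets C13) ⇐ Sharpless epoxidation of a Z-allylic alcohol (oxirane, first ring) ⇐ Still–Gennari olefination.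
4. C8 carbinol ⇐ (S)-dehydrolinalool from geraniol (Sharpless epoxidation, epoxy chloride fragmentation); the alkyne is a masked vinyl group, unmasked by Lindlar reduction after the oxidative cleavages.
5. Enal ⇐ Negishi carboalumination of pent-1-en-4-yne.

Assumption and convention: pent-1-en-4-yne is taken as a catalogue chemical; locants C1–C20 in the text are the cembrane locants of the target (C1 = ring CH bearing the lactone α-carbon C15, C2 = CH–O, C16 = lactone C=O, C17 = exocyclic CH2), and CIP letters in names are recomputed for each compound.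

## Route

Step 1
Reactants: 1 pent-1-en-4-yne
Product: 4 (2E)-3-methylhexa-2,5-dien-1-ol, via alkenyldimethylalane 2 (not isolated), via lithium alkenylaluminate 3 (not isolated)
Conditions: AlMe3 (2 equiv), Cp2ZrCl2 (0.25 equiv), CH2Cl2, 0 °C to rt; n-BuLi, THF, −78 °C; (CH2O)n, rt; aq. work-up
Reagents that add atoms: trimethylaluminium, C[Al](C)C; formaldehyde (as paraformaldehyde), C=O
Why: Negishi zirconium-catalysed carboalumination adds Me and Al syn and regioselectively across the terminal alkyne (the isolated alkene is inert), so hydroxymethylation of the alkenylaluminate gives only the E trisubstituted allylic alcohol.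

Step 2
Reactants: 4 (2E)-3-methylhexa-2,5-dien-1-ol
Product: 5 (2E)-3-methylhexa-2,5-dienal
Conditions: MnO2 (activated, excess), CH2Cl2, rt
Reagents that add atoms: none
Why: Neutral allylic oxidation with MnO2 touches only the allylic alcohol, so the E geometry and the skipped diene are kept; the enal is used fresh.

Step 3
Reactants: 6 geraniol
Product: 7 (2S,3S)-2,3-epoxygeraniol
Conditions: Ti(OiPr)4 (5 mol%), L-(+)-diethyl tartrate (7 mol%), t-BuOOH, 4 Å MS, CH2Cl2, −20 °C
Reagents that add atoms: tert-butyl hydroperoxide, CC(C)(C)OO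
Why: Katsuki–Sharpless asymmetric epoxidation of an E trisubstituted allylic alcohol; L-(+)-tartrate gives the (2S,3S)-epoxide, which fixes the later C8 centre as S.

Step 4
Reactants: 7 (2S,3S)-2,3-epoxygeraniol
Product: 8 (2S,3R)-3-(chloromethyl)-2-methyl-2-(4-methylpent-3-en-1-yl)oxirane
Conditions: PPh3, CCl4, NaHCO3, reflux
Reagents that add atoms: carbon tetrachloride, ClC(Cl)(Cl)Cl
Why: Appel chlorination under neutral conditions replaces only the primary hydroxyl; no stereocentre is touched (one CIP letter changes because Cl outranks O).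

Step 5
Reactants: 8 epoxygeranyl chloride
Product: 10 (3S)-3,7-dimethyloct-6-en-1-yn-3-ol, via chlorovinyl lithium alkoxide 9 (not isolated)
Conditions: n-BuLi (3.1 equiv), THF, −40 °C to 0 °C; H2O
Reagents that add atoms: none
Why: Base-induced fragmentation of a 2,3-epoxy chloride (α-lithiation, β-elimination to the chlorovinyl alkoxide, then loss of LiCl) gives the tertiary propargylic alcohol; the C–O bond at the quaternary carbon is never broken, so S is retained.

Step 6
Reactants: 10 (S)-dehydrolinalool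
Product: 11 triethyl{[(3S)-3,7-dimethyloct-6-en-1-yn-3-yl]oxy}silane
Conditions: Et3SiOTf, 2,6-lutidine, CH2Cl2, −78 to 0 °C
Reagents that add atoms: triethylsilyl triflate, CC[Si](CC)(CC)OS(=O)(=O)C(F)(F)F
Why: Silyl triflate silylation is forceful enough for the hindered tertiary alcohol; the ether withstands the basic, oxidative and reductive steps that follow and is removed by fluoride.

Step 7
Reactants: 11 silyl ether of (S)-dehydrolinalool
Product: 13 (4S)-4-methyl-4-(triethylsilyloxy)hex-5-ynal, via secondary ozonide 12 (not isolated)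
Conditions: O3, CH2Cl2, −78 °C (stopped at the end point); PPh3, −78 °C to rt
Reagents that add atoms: ozone, [O-][O+]=O
Why: Ozonolysis with reductive work-up; the electron-rich trisubstituted alkene reacts far faster than the terminal alkyne.

Step 8
Reactants: 13 (4S)-4-methyl-4-(triethylsilyloxy)hex-5-ynal
Product: 14 methyl (2Z,6S)-2,6-dimethyl-6-(triethylsilyloxy)oct-2-en-7-ynoate
Conditions: (CF3CH2O)2P(O)CH(CH3)CO2Me, KN(SiMe3)2, 18-crown-6, THF, −78 °C
Reagents that add atoms: methyl 2-[bis(2,2,2-trifluoroethoxy)phosphoryl]propanoate, COC(=O)C(C)P(=O)(OCC(F)(F)F)OCC(F)(F)F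
Why: Still–Gennari olefination is kinetically Z-selective, placing C10 cis to the future C13 carbon as the cis-epoxide requires.

Step 9
Reactants: 14 Z-enoate
Product: 15 (2Z,6S)-2,6-dimethyl-6-(triethylsilyloxy)oct-2-en-7-yn-1-ol
Conditions: i-Bu2AlH (2.5 equiv), CH2Cl2, −78 °C
Reagents that add atoms: none
Why: 1,2-Reduction of the enoate by the aluminium hydride at low temperature gives the Z-allylic alcohol without isomerisation or alkyne hydroalumination.

Step 10
Reactants: 15 Z-allylic alcohol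
Product: 16 {(2R,3S)-2-methyl-3-[(3S)-3-methyl-3-(triethylsilyloxy)pent-4-yn-1-yl]oxiran-2-yl}methanol
Conditions: Ti(OiPr)4 (0.3 equiv), D-(−)-diethyl tartrate (0.36 equiv), t-BuOOH, 4 Å MS, CH2Cl2, −20 °C
Reagents that add atoms: tert-butyl hydroperoxide, CC(C)(C)OO
Why: Katsuki–Sharpless asymmetric epoxidation with D-(−)-tartrate delivers oxygen to the face that gives the target's C11/C12 configuration (cis-epoxide from the Z-alkene); the reaction is slow for Z substrates but the wrong-face product is a separable diastereomer because C8 is already fixed.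

Step 11
Reactants: 16 epoxy alcohol
Product: 17 (2S,3S)-2-methyl-3-[(3S)-3-methyl-3-(triethylsilyloxy)pent-4-yn-1-yl]oxirane-2-carbaldehyde
Conditions: Dess–Martin periodinane, NaHCO3, CH2Cl2, 0 °C to rt
Reagents that add atoms: none
Why: Dess–Martin oxidation is neutral and spares the epoxide and silyl ether; the α-carbon is quaternary, so the aldehyde cannot epimerise.

Step 12
Reactants: 17 epoxy aldehyde
Product: 19 (1R)-1-{(2R,3S)-2-methyl-3-[(3S)-3-methyl-3-(triethylsilyloxy)pent-4-yn-1-yl]oxiran-2-yl}but-3-en-1-ol, via diisopinocampheylborinate ester 18 (not isolated)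
Conditions: CH2=CHCH2MgBr, (+)-Ipc2BOMe (from (−)-α-pinene), Et2O, −78 °C to rt; 17, −78 °C; NaOH, H2O2, 0 °C
Reagents that add atoms: allylmagnesium bromide, C=CC[Mg]Br (allyl group, delivered through (−)-Ipc2B(allyl))
Why: Brown asymmetric allylboration through a chair transition state attacks the Re face of the aldehyde, which is also the face favoured by the Cornforth/Felkin arrangement of the α-epoxy aldehyde (matched pair), and sets C13 as R.

Step 13
Reactants: 19 homoallylic alcohol
Product: 20 triethyl{[(1R)-1-{(2S,3S)-2-methyl-3-[(3S)-3-methyl-3-(triethylsilyloxy)pent-4-yn-1-yl]oxiran-2-yl}but-3-en-1-yl]oxy}silane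
Conditions: Et3SiCl, imidazole, DMAP (cat.), DMF, rt
Reagents that add atoms: chlorotriethylsilane, CC[Si](Cl)(CC)CC
Why: Chlorosilane/imidazole silylation avoids Lewis-acidic silyl triflates next to the epoxide; a β-silyloxy group (unlike a β-acetoxy group) survives the aldehyde chemistry that follows.

Step 14
Reactants: 20 bis(triethylsilyl) ether
Product: 22 (3R)-3-{(2S,3S)-2-methyl-3-[(3S)-3-methyl-3-(triethylsilyloxy)pent-4-yn-1-yl]oxiran-2-yl}-3-(triethylsilyloxy)propanal, via vicinal diol 21 (not isolated)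
Conditions: OsO4 (2 mol%), NaIO4 (4 equiv), 2,6-lutidine, dioxane/H2O 3:1, rt
Reagents that add atoms: osmium tetroxide, O=[Os](=O)(=O)=O; sodium periodate (reoxidant), [Na+].[O-]I(=O)(=O)=O
Why: Lemieux–Johnson cleavage; OsO4 dihydroxylates only the terminal alkene (the alkyne is inert) and periodate cleaves the diol, while lutidine buffering protects the epoxide and silyl ethers.

Step 15
Reactants: 22 alkynyl aldehyde
Product: 23 (3R)-3-{(2S,3S)-2-methyl-3-[(3S)-3-methyl-3-(triethylsilyloxy)pent-4-en-1-yl]oxiran-2-yl}-3-(triethylsilyloxy)propanal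
Conditions: H2 (1 atm), Pd/CaCO3 poisoned with Pb(OAc)2 (Lindlar catalyst), quinoline, EtOAc, rt
Reagents that add atoms: none
Why: Lindlar semi-hydrogenation of a terminal propargylic ether stops at the vinyl group (the dehydrolinalool-to-linalool reduction) and leaves aldehyde, epoxide and silyl ethers alone; with both oxidative cleavages done, the vinyl group can now be revealed.

Step 16
Reactants: 23 vinyl aldehyde
Product: 24 methyl (3RS,5R)-3-hydroxy-2-methylidene-5-{(2S,3S)-2-methyl-3-[(3S)-3-methyl-3-(triethylsilyloxy)pent-4-en-1-yl]oxiran-2-yl}-5-(triethylsilyloxy)pentanoate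
Conditions: methyl acrylate (excess), DABCO (1 equiv), neat, rt, 3–5 d
Reagents that add atoms: methyl acrylate, C=CC(=O)OC
Why: Morita–Baylis–Hillman reaction of an unhindered aliphatic aldehyde; the new carbinol centre is destroyed in the next step, so its configuration does not matter.

Step 17
Reactants: 24 Baylis–Hillman adduct
Product: 25 methyl (2Z,5R)-2-(bromomethyl)-5-{(2S,3S)-2-methyl-3-[(3S)-3-methyl-3-(triethylsilyloxy)pent-4-en-1-yl]oxiran-2-yl}-5-(triethylsilyloxy)pent-2-enoate
Conditions: NBS, Me2S, CH2Cl2, 0 °C to rt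
Reagents that add atoms: N-bromosuccinimide, O=C1CCC(=O)N1Br
Why: Corey–Kim-type activation of the alcohol followed by SN2′ attack of bromide gives the rearranged primary allylic bromide with the chain trans to the ester (Z), the normal outcome for Baylis–Hillman adducts, under acid-free conditions.

Step 18
Reactants: 25 (Z)-allylic bromide; 5 (2E)-3-methylhexa-2,5-dienal
Product: 28 (4S,5S)-3-methylidene-5-[(1E)-2-methylpenta-1,4-dien-1-yl]-4-[(2R)-2-{(2S,3S)-2-methyl-3-[(3S)-3-methyl-3-(triethylsilyloxy)pent-4-en-1-yl]oxiran-2-yl}-2-(triethylsilyloxy)ethyl]oxolan-2-one, via allylindium dibromide 26 (not isolated), via syn hydroxy ester 27 (not isolated)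
Conditions: In powder (1.5 equiv), THF/H2O 1:1, rt; PPTS (cat.), CH2Cl2, rt; chromatographic separation of the two cis-lactones
Reagents that add atoms: none
Why: Intermolecular indium-mediated Barbier 2-(alkoxycarbonyl)allylation: the Z-configured allylindium adds 1,2 to the enal through a closed chair transition state with the C14 chain axial, giving the syn adduct, which lactonises to the cis-lactone (C1/C2 relative configuration); the distant C13 centre gives little face bias, so roughly equal amounts of the (1S,2S) lactone 28 and its (1R,2R) cis diastereomer are expected and are separated by chromatography.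

Step 19
Reactants: 28 cis-lactone bis(silyl) ether
Product: 29 (4S,5S)-4-[(2R)-2-hydroxy-2-{(2R,3S)-3-[(3S)-3-hydroxy-3-methylpent-4-en-1-yl]-2-methyloxiran-2-yl}ethyl]-3-methylidene-5-[(1E)-2-methylpenta-1,4-dien-1-yl]oxolan-2-one
Conditions: Bu4NF (3 equiv), AcOH (3 equiv), THF, 0 °C to rt
Reagents that add atoms: none
Why: Acetic acid-buffered fluoride removes both triethylsilyl ethers without base-induced oxa-Michael addition to the methylene lactone or Payne rearrangement of the epoxy alcohol.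

Step 20
Reactants: 29 lactone diol
Product: 30 (1S,2S,3E,6E,8S,11S,12R,13R)-11,12-epoxy-8,13-dihydroxycembra-3,6,15(17)-trien-16,2-olide
Conditions: second-generation Grubbs catalyst RuCl2(=CHPh)(H2IMes)(PCy3) (10 mol%), 1,4-benzoquinone (20 mol%), CH2Cl2 (1 mM), 40 °C
Reagents that add atoms: none
Why: Ring-closing metathesis between the allyl terminus and the vinyl carbinol (the free allylic hydroxyl helps turnover); the fully substituted allylic carbon should favour the E alkene, and the methylene lactone cannot compete because closure onto it would need a trans-cycloheptene.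

Step 21
Reactants: 30 macrocyclic diol
Product: 31 (1S,2S,3E,6E,8S,11S,12S,13R)-13-acetoxy-11,12-epoxy-8-hydroxycembra-3,6,15(17)-trien-16,2-olide (target)
Conditions: Ac2O, pyridine, DMAP (cat.), CH2Cl2, 0 °C to rt
Reagents that add atoms: acetic anhydride, CC(=O)OC(C)=O
Why: DMAP-catalysed acetylation takes the secondary C13 alcohol and leaves the tertiary allylic C8 alcohol, which does not acylate under these conditions.

## Compound list

1 | pent-1-en-4-yne | C#CCC=C | starting material
2 | (E)-dimethyl(2-methylpenta-1,4-dien-1-yl)alane (formed in situ) | C[Al](C)/C=C(\C)CC=C | intermediate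
3 | lithium (E)-butyl(dimethyl)(2-methylpenta-1,4-dien-1-yl)aluminate (formed in situ) | [Li+].CCCC[Al-](C)(C)/C=C(\C)CC=C | intermediate
4 | (2E)-3-methylhexa-2,5-dien-1-ol | OC/C=C(\C)CC=C | intermediate
5 | (2E)-3-methylhexa-2,5-dienal | O=C/C=C(\C)CC=C | intermediate
6 | geraniol, (2E)-3,7-dimethylocta-2,6-dien-1-ol | OC/C=C(\C)CCC=C(C)C | starting material
7 | (2S,3S)-2,3-epoxygeraniol, [(2S,3S)-3-methyl-3-(4-methylpent-3-en-1-yl)oxiran-2-yl]methanol | OC[C@@H]1O[C@@]1(C)CCC=C(C)C | intermediate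
8 | (2S,3R)-3-(chloromethyl)-2-methyl-2-(4-methylpent-3-en-1-yl)oxirane | ClC[C@@H]1O[C@@]1(C)CCC=C(C)C | intermediate
9 | lithium (3S)-1-chloro-3,7-dimethylocta-1,6-dien-3-olate, C1=C2 geometry undefined (formed in situ) | ClC=C[C@@](C)([O-])CCC=C(C)C.[Li+] | intermediate
10 | (3S)-3,7-dimethyloct-6-en-1-yn-3-ol, (S)-dehydrolinalool | C#C[C@@](C)(O)CCC=C(C)C | intermediate
11 | triethyl{[(3S)-3,7-dimethyloct-6-en-1-yn-3-yl]oxy}silane | C#C[C@@](C)(O[Si](CC)(CC)CC)CCC=C(C)C | intermediate
12 | 3,3-dimethyl-5-[(3S)-3-methyl-3-(triethylsilyloxy)pent-4-yn-1-yl]-1,2,4-trioxolane, epimers at C5 (formed in situ) | C#C[C@@](C)(O[Si](CC)(CC)CC)CCC1OOC(C)(C)O1 | intermediate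
13 | (4S)-4-methyl-4-(triethylsilyloxy)hex-5-ynal | C#C[C@@](C)(O[Si](CC)(CC)CC)CCC=O | intermediate
14 | methyl (2Z,6S)-2,6-dimethyl-6-(triethylsilyloxy)oct-2-en-7-ynoate | C#C[C@@](C)(O[Si](CC)(CC)CC)CC/C=C(/C)C(=O)OC | intermediate
15 | (2Z,6S)-2,6-dimethyl-6-(triethylsilyloxy)oct-2-en-7-yn-1-ol | C#C[C@@](C)(O[Si](CC)(CC)CC)CC/C=C(/C)CO | intermediate
16 | {(2R,3S)-2-methyl-3-[(3S)-3-methyl-3-(triethylsilyloxy)pent-4-yn-1-yl]oxiran-2-yl}methanol | C#C[C@@](C)(O[Si](CC)(CC)CC)CC[C@@H]1O[C@]1(C)CO | intermediate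
17 | (2S,3S)-2-methyl-3-[(3S)-3-methyl-3-(triethylsilyloxy)pent-4-yn-1-yl]oxirane-2-carbaldehyde | C#C[C@@](C)(O[Si](CC)(CC)CC)CC[C@@H]1O[C@]1(C)C=O | intermediate
18 | bis[(1S,2R,3S,5S)-isopinocampheyl]borinate ester of alcohol 19 (formed in situ) | C#C[C@@](C)(O[Si](CC)(CC)CC)CC[C@@H]1O[C@]1(C)[C@H](OB([C@H]2C[C@H]3C[C@@H]([C@@H]2C)C3(C)C)[C@H]2C[C@H]3C[C@@H]([C@@H]2C)C3(C)C)CC=C | intermediate
19 | (1R)-1-{(2R,3S)-2-methyl-3-[(3S)-3-methyl-3-(triethylsilyloxy)pent-4-yn-1-yl]oxiran-2-yl}but-3-en-1-ol | C#C[C@@](C)(O[Si](CC)(CC)CC)CC[C@@H]1O[C@]1(C)[C@H](O)CC=C | intermediate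
20 | triethyl{[(1R)-1-{(2S,3S)-2-methyl-3-[(3S)-3-methyl-3-(triethylsilyloxy)pent-4-yn-1-yl]oxiran-2-yl}but-3-en-1-yl]oxy}silane | C#C[C@@](C)(O[Si](CC)(CC)CC)CC[C@@H]1O[C@]1(C)[C@H](O[Si](CC)(CC)CC)CC=C | intermediate
21 | (2RS,4R)-4-{(2S,3S)-2-methyl-3-[(3S)-3-methyl-3-(triethylsilyloxy)pent-4-yn-1-yl]oxiran-2-yl}-4-(triethylsilyloxy)butane-1,2-diol (formed in situ) | C#C[C@@](C)(O[Si](CC)(CC)CC)CC[C@@H]1O[C@]1(C)[C@H](O[Si](CC)(CC)CC)CC(O)CO | intermediate
22 | (3R)-3-{(2S,3S)-2-methyl-3-[(3S)-3-methyl-3-(triethylsilyloxy)pent-4-yn-1-yl]oxiran-2-yl}-3-(triethylsilyloxy)propanal | C#C[C@@](C)(O[Si](CC)(CC)CC)CC[C@@H]1O[C@]1(C)[C@H](O[Si](CC)(CC)CC)CC=O | intermediate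
23 | (3R)-3-{(2S,3S)-2-methyl-3-[(3S)-3-methyl-3-(triethylsilyloxy)pent-4-en-1-yl]oxiran-2-yl}-3-(triethylsilyloxy)propanal | C=C[C@@](C)(O[Si](CC)(CC)CC)CC[C@@H]1O[C@]1(C)[C@H](O[Si](CC)(CC)CC)CC=O | intermediate
24 | methyl (3RS,5R)-3-hydroxy-2-methylidene-5-{(2S,3S)-2-methyl-3-[(3S)-3-methyl-3-(triethylsilyloxy)pent-4-en-1-yl]oxiran-2-yl}-5-(triethylsilyloxy)pentanoate | C=C[C@@](C)(O[Si](CC)(CC)CC)CC[C@@H]1O[C@]1(C)[C@H](O[Si](CC)(CC)CC)CC(O)C(=C)C(=O)OC | intermediate
25 | methyl (2Z,5R)-2-(bromomethyl)-5-{(2S,3S)-2-methyl-3-[(3S)-3-methyl-3-(triethylsilyloxy)pent-4-en-1-yl]oxiran-2-yl}-5-(triethylsilyloxy)pent-2-enoate | C=C[C@@](C)(O[Si](CC)(CC)CC)CC[C@@H]1O[C@]1(C)[C@H](O[Si](CC)(CC)CC)C/C=C(\CBr)C(=O)OC | intermediate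
26 | allylindium dibromide from 25, methyl (2Z,5R)-2-[(dibromoindiganyl)methyl]pent-2-enoate with the same C5 substituents (formed in situ) | C=C[C@@](C)(O[Si](CC)(CC)CC)CC[C@@H]1O[C@]1(C)[C@H](O[Si](CC)(CC)CC)C/C=C(\C[In](Br)Br)C(=O)OC | intermediate
27 | methyl (3S,4S,5E)-4-hydroxy-6-methyl-2-methylidene-3-[(2R)-2-{(2S,3S)-2-methyl-3-[(3S)-3-methyl-3-(triethylsilyloxy)pent-4-en-1-yl]oxiran-2-yl}-2-(triethylsilyloxy)ethyl]nona-5,8-dienoate (formed in situ) | C=C[C@@](C)(O[Si](CC)(CC)CC)CC[C@@H]1O[C@]1(C)[C@H](O[Si](CC)(CC)CC)C[C@@H](C(=C)C(=O)OC)[C@@H](O)/C=C(\C)CC=C | intermediate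
28 | (4S,5S)-3-methylidene-5-[(1E)-2-methylpenta-1,4-dien-1-yl]-4-[(2R)-2-{(2S,3S)-2-methyl-3-[(3S)-3-methyl-3-(triethylsilyloxy)pent-4-en-1-yl]oxiran-2-yl}-2-(triethylsilyloxy)ethyl]oxolan-2-one | C=C[C@@](C)(O[Si](CC)(CC)CC)CC[C@@H]1O[C@]1(C)[C@H](O[Si](CC)(CC)CC)C[C@H]2C(=C)C(=O)O[C@H]2/C=C(\C)CC=C | intermediate
29 | (4S,5S)-4-[(2R)-2-hydroxy-2-{(2R,3S)-3-[(3S)-3-hydroxy-3-methylpent-4-en-1-yl]-2-methyloxiran-2-yl}ethyl]-3-methylidene-5-[(1E)-2-methylpenta-1,4-dien-1-yl]oxolan-2-one | C=C[C@@](C)(O)CC[C@@H]1O[C@]1(C)[C@H](O)C[C@H]2C(=C)C(=O)O[C@H]2/C=C(\C)CC=C | intermediate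
30 | (1S,2S,3E,6E,8S,11S,12R,13R)-11,12-epoxy-8,13-dihydroxycembra-3,6,15(17)-trien-16,2-olide | C=C1C(=O)O[C@H]2/C=C(\C)C/C=C/[C@@](C)(O)CC[C@@H]3O[C@]3(C)[C@H](O)C[C@@H]12 | intermediate
31 | (1S,2S,3E,6E,8S,11S,12S,13R)-13-acetoxy-11,12-epoxy-8-hydroxycembra-3,6,15(17)-trien-16,2-olide, CNP0288879.2 | C=C1C(=O)O[C@H]2/C=C(\C)C/C=C/[C@@](C)(O)CC[C@@H]3O[C@]3(C)[C@H](OC(C)=O)C[C@@H]12 | target

## Step count and weak points

Total: 21 steps (2 for the enal, 15 for the bromide, 4 after the union). Longest linear sequence: 19 steps, from geraniol 6 to target 31 (steps 3–21).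

**Step 18 (fragment union).** The syn/cis relationship is dependable, but the achiral enal is not steered by the remote C13 centre. About half of the material is therefore expected as the (1R,2R) cis-lactone, and the lactonisation needs mild acid next to an allylic C–O bond. The fallback sets out from bromide 25 and returns at lactone 28, replacing the metal-mediated addition by a catalyst-controlled allylboration. 25 is borylated with B2pin2 and Pd2(dba)3 in DMSO at 50 °C to give the linear allylboronate, methyl (2E,5R)-5-{(2S,3S)-2-methyl-3-[(3S)-3-methyl-3-(triethylsilyloxy)pent-4-en-1-yl]oxiran-2-yl}-2-[(4,4,5,5-tetramethyl-1,3,2-dioxaborolan-2-yl)methyl]-5-(triethylsilyloxy)pent-2-enoate F1. F1 and enal 5 are combined in toluene at −30 °C with 5–10 mol% of the chiral BINOL phosphoric acid (R)-TRIP. By analogy with aryl aldehydes this enantiomer should direct the boronate to the Re face of 5 through the same closed chair (the antipode is used if the sense proves opposite). The product is the pinacol borate ester of hydroxy ester 27 F2, which lactonises on warming with loss of the methyl borate to give 28.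

**Step 20 (macrocyclisation).** The vinyl group sits on a fully substituted carbon, the E/Z ratio in the 14-membered ring is not guaranteed, and the methylene lactone can tie up the ruthenium carbene. The fallback sets out from diol 29 and returns at macrocycle 30, masking the acrylate unit during ring closure. Me2NH in THF adds to the methylene group to give the amine adduct, (4S,5R)-3-[(dimethylamino)methyl]-4-[(2R)-2-hydroxy-2-{(2R,3S)-3-[(3S)-3-hydroxy-3-methylpent-4-en-1-yl]-2-methyloxiran-2-yl}ethyl]-5-[(1E)-2-methylpenta-1,4-dien-1-yl]oxolan-2-one F3. Its camphorsulfonate salt is cyclised with the same second-generation Grubbs catalyst in toluene at 80 °C, where the ring can equilibrate towards the E alkene, giving after basification the macrocyclic amine, (1S,2R,3E,6E,8S,11S,12R,13R)-17-(dimethylamino)-11,12-epoxy-8,13-dihydroxycembra-3,6-dien-16,2-olide F4. MeI converts F4 into the quaternary salt, the N-methyl iodide of F4 F5, and aqueous NaHCO3 eliminates the amine to restore the methylene lactone of 30.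

**Step 16 (Baylis–Hillman reaction).** The reaction takes days, and DABCO can eliminate the β-silyloxy group of aldehyde 23. The fallback sets out from aldehyde 23 and returns at adduct 24, replacing amine catalysis by vinylalumination. Methyl propiolate is hydroaluminated with i-Bu2AlH and N-methylmorpholine N-oxide in THF at 0 °C, and the resulting α-(methoxycarbonyl)vinylalane adds to 23 within hours at 0 °C to give the same alcohol 24; no new route compound arises.

Further compounds

F1 | step 18 | methyl (2E,5R)-5-{(2S,3S)-2-methyl-3-[(3S)-3-methyl-3-(triethylsilyloxy)pent-4-en-1-yl]oxiran-2-yl}-2-[(4,4,5,5-tetramethyl-1,3,2-dioxaborolan-2-yl)methyl]-5-(triethylsilyloxy)pent-2-enoate | C=C[C@@](C)(O[Si](CC)(CC)CC)CC[C@@H]1O[C@]1(C)[C@H](O[Si](CC)(CC)CC)C/C=C(\CB2OC(C)(C)C(C)(C)O2)C(=O)OC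
F2 | step 18 | pinacol borate ester of hydroxy ester 27 (O–B at C2) | C=C[C@@](C)(O[Si](CC)(CC)CC)CC[C@@H]1O[C@]1(C)[C@H](O[Si](CC)(CC)CC)C[C@@H](C(=C)C(=O)OC)[C@@H](OB2OC(C)(C)C(C)(C)O2)/C=C(\C)CC=C
F3 | step 20 | (4S,5R)-3-[(dimethylamino)methyl]-4-[(2R)-2-hydroxy-2-{(2R,3S)-3-[(3S)-3-hydroxy-3-methylpent-4-en-1-yl]-2-methyloxiran-2-yl}ethyl]-5-[(1E)-2-methylpenta-1,4-dien-1-yl]oxolan-2-one, C3 epimers | C=C[C@@](C)(O)CC[C@@H]1O[C@]1(C)[C@H](O)C[C@H]2C(CN(C)C)C(=O)O[C@H]2/C=C(\C)CC=C
F4 | step 20 | (1S,2R,3E,6E,8S,11S,12R,13R)-17-(dimethylamino)-11,12-epoxy-8,13-dihydroxycembra-3,6-dien-16,2-olide, C15 epimers | CN(C)CC1C(=O)O[C@H]2/C=C(\C)C/C=C/[C@@](C)(O)CC[C@@H]3O[C@]3(C)[C@H](O)C[C@@H]12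
F5 | step 20 | N-methyl iodide of F4 (17-trimethylammonio salt) | C[N+](C)(C)CC1C(=O)O[C@H]2/C=C(\C)C/C=C/[C@@](C)(O)CC[C@@H]3O[C@]3(C)[C@H](O)C[C@@H]12.[I-]
F0 | step 16 | none | none
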